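**Retrosynthetic overview**
1. Feature: in the target the lactone ring O1–C2(=O)–C3–C4–C5 is the sum of an alkyne (C3≡C4), an aldehyde (C5=O1) and CO (C2). The C4–Br bond marks the place for a silicon atom that is also bound, through oxygen, to the exocyclic carbon C6.
2. 23 ⇐ 22 (O-desilylation) ⇐ 18 (two Br2/Et3N cycles at C6) ⇐ 16 (mesylate elimination, C5=C6) ⇐ 14 (Br for Si at C4, C6–O–Si cleaved).
3. 14 ⇐ 13 + CO: carbonylative [2+2+1] of the silicon-tethered ynal, forming C4–C5, C2–C3 and C2–O1.
4. 13 ⇐ 11 (ozonolysis) ⇐ 6 + iPr2SiCl2 + allyl alcohol; 6 ⇐ 3 (asymmetric transfer hydrogenation sets C1′) ⇐ butanoyl chloride + bis(trimethylsilyl)acetylene.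
5. Ring order: the butenolide and the temporary 1,2-oxasilolane (C4, Si, O, C6, C5) close together in step 7; the oxasilolane is opened again in step 8.

Key step: step 7

Remark: C5 of 14 to 17 is formed without control and is carried as an epimer mixture, because it becomes sp2 in step 9. The (R)-alkynol is made by asymmetric reduction, not by enzymatic resolution, because propyl and ethynyl are too similar in size for a dependable resolution.

**Step 1**
Reactants: 1 butanoyl chloride; 2 bis(trimethylsilyl)acetylene
Product: 3 1-(trimethylsilyl)hex-1-yn-3-one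
Conditions: AlCl3 (1.1 equiv), CH2Cl2, 0 °C
Reagents that add atoms: none
Why: Friedel–Crafts-type acylation of the bis-silylalkyne (ipso-acyldesilylation through a β-silyl vinyl cation) should stop after one acylation because the ynone is deactivated.

**Step 2**
Reactants: 3 1-(trimethylsilyl)hex-1-yn-3-one
Product: 4 (3R)-1-(trimethylsilyl)hex-1-yn-3-ol
Conditions: Ru[(R,R)-TsDPEN](p-cymene) (1 mol %), iPrOH, rt
Reagents that add atoms: none
Why: Noyori asymmetric transfer hydrogenation of an alkynyl ketone, in which the alkynyl group takes the place of the aryl group of acetophenone in the concerted hydride/proton transfer, so the (R,R) catalyst should give the (R) carbinol, the future C1′.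

**Step 3**
Reactants: 4 (3R)-1-(trimethylsilyl)hex-1-yn-3-ol
Product: 5 (3R)-3-(tert-butyldimethylsilyloxy)-1-(trimethylsilyl)hex-1-yne
Conditions: TBSCl, imidazole, DMF, rt
Reagents that add atoms: tert-butyldimethylsilyl chloride, CC(C)(C)[Si](C)(C)Cl
Why: imidazole-promoted O-silylation of a secondary alcohol, which does not touch the stereocentre.

**Step 4**
Reactants: 5 (3R)-3-(tert-butyldimethylsilyloxy)-1-(trimethylsilyl)hex-1-yne
Product: 6 (3R)-3-(tert-butyldimethylsilyloxy)hex-1-yne
Conditions: K2CO3 (0.2 equiv), MeOH, rt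
Reagents that add atoms: none
Why: methoxide-induced protodesilylation cleaves the C(sp)–Si bond, while the O–TBS ether is inert under these conditions.

**Step 5**
Reactants: 6 (3R)-3-(tert-butyldimethylsilyloxy)hex-1-yne; 7 dichlorodiisopropylsilane; 8 allyl alcohol
Product: 11 (allyloxy)[(3R)-3-(tert-butyldimethylsilyloxy)hex-1-yn-1-yl]diisopropylsilane, via lithium acetylide 9 (not isolated), via alkynylchlorosilane 10 (not isolated)
Conditions: n-BuLi, THF, −78 °C; added to iPr2SiCl2 (3 equiv), THF, −78 °C to rt; excess silane evaporated; allyl alcohol, imidazole, CH2Cl2, 0 °C to rt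
Reagents that add atoms: none
Why: acetylide substitution at silicon should stop at mono-alkynylation because of the excess dichlorosilane and the two isopropyl groups, and the remaining Si–Cl bond is then capped by O-silylation of allyl alcohol.

**Step 6**
Reactants: 11 (allyloxy)[(3R)-3-(tert-butyldimethylsilyloxy)hex-1-yn-1-yl]diisopropylsilane
Product: 13 2-({[(3R)-3-(tert-butyldimethylsilyloxy)hex-1-yn-1-yl]diisopropylsilyl}oxy)acetaldehyde, via ozonide 12 (not isolated)
Conditions: O3, CH2Cl2, −78 °C (stopped at the first blue tinge); PPh3, −78 °C to rt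
Reagents that add atoms: ozone, [O-][O+]=O
Why: ozonolysis with reductive work-up, relying on the terminal alkene reacting with ozone far faster than the silyl-substituted alkyne.

**Step 7**
Reactants: 13 2-({[(3R)-3-(tert-butyldimethylsilyloxy)hex-1-yn-1-yl]diisopropylsilyl}oxy)acetaldehyde
Product: 14 silicon-bridged bicyclic butenolide: furan-2(5H)-one with the (1R)-1-(tert-butyldimethylsilyloxy)butyl group on C3 and a Si(iPr)2–O–CH2 bridge from C4 (Si) to C5 (CH2 = C6), C5 epimers
Conditions: Ru3(CO)12 (3 mol %), CO (10 atm), toluene, 160 °C, autoclave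
Reagents that add atoms: carbon monoxide, [C-]#[O+]
Why: Proposed new method: a zerovalent ruthenium carbonyl fragment binds the alkyne and the aldehyde C=O of 13 and couples them oxidatively to an oxaruthenacyclopentene (C4–C5 bond), CO inserts into the Ru–C3 bond, and C2–O1 reductive elimination releases the lactone and returns the catalyst. The closest known reactions are the Ru3(CO)12-catalysed cyclocarbonylation of 1,6-yne-aldehydes with silyl-capped alkynes to bicyclic butenolides (with its Mo(CO)6/DMSO counterpart) and silicon-tethered Pauson–Khand reactions; a Si–O–CH2 tether that puts silicon on the inner alkyne carbon has not been used. The 1,2-oxasilolane ring (C4, Si, O, C6, C5) is closed 5-exo-dig by the C4–C5 coupling, and the butenolide (O1, C2, C3, C4, C5) by the carbonylative [2+2+1] closure, C2–C3 first and C2–O1 second. C5 is the only new stereocentre; it is not controlled (C1′ is remote) and both epimers are used because C5 becomes sp2 in step 9. The step needs regioselectivity opposite to the intermolecular preference of silylalkynes, and chemoselectivity over aldehyde decarbonylation and alkyne oligomerisation: the three-atom tether lets only the silicon-bearing carbon reach C5, the two isopropyl groups favour the folded conformer, and CO pressure keeps acyl formation ahead of decarbonylation.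

**Step 8**
Reactants: 14 silicon-bridged bicyclic butenolide
Product: 16 4-bromo-3-[(1R)-1-(tert-butyldimethylsilyloxy)butyl]-5-(hydroxymethyl)furan-2(5H)-one (C5 epimers), via bromosilyl ether 15 (not isolated)
Conditions: Br2 (1.1 equiv), CH2Cl2, −20 °C to rt, dark; then HF·pyridine, pyridine, THF, 0 °C
Reagents that add atoms: bromine, BrBr
Why: Proposed new method: Br2 should form a bromonium ion on the only C=C of 14, and the C4–Si bond, β to the charge developing at C3, is then cleaved by bromide so that bromine replaces silicon with retention (a dibromide formed instead should lose silicon and the C3 bromide under the fluoride of the second stage and give the same alkene), after which HF·pyridine cleaves the labile primary halosilyl ether but not the hindered secondary TBS ether; the closest known reactions are bromo- and iododesilylation of vinylsilanes and of alkylidene oxasilacyclopentanes, which have not been shown for silicon on the β-carbon of an unsaturated lactone, where the cation lies α to the carbonyl.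

**Step 9**
Reactants: 16 4-bromo-3-[(1R)-1-(tert-butyldimethylsilyloxy)butyl]-5-(hydroxymethyl)furan-2(5H)-one
Product: 18 4-bromo-3-[(1R)-1-(tert-butyldimethylsilyloxy)butyl]-5-methylidenefuran-2(5H)-one, via mesylate 17 (not isolated)
Conditions: MsCl, Et3N (4 equiv), CH2Cl2, 0 °C to rt
Reagents that add atoms: none
Why: mesylation followed by E1cB elimination through the furanolate of the butenolide, in which the C6 mesylate should leave far faster than the C1′ silyloxy group, erases the uncontrolled C5 centre.

**Step 10**
Reactants: 18 4-bromo-3-[(1R)-1-(tert-butyldimethylsilyloxy)butyl]-5-methylidenefuran-2(5H)-one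
Product: 20 4-bromo-5-(bromomethylidene)-3-[(1R)-1-(tert-butyldimethylsilyloxy)butyl]furan-2(5H)-one (Z/E mixture), via dibromide 19 (not isolated)
Conditions: Br2 (1.05 equiv), CH2Cl2, 0 °C; then Et3N, 0 °C to rt
Reagents that add atoms: bromine, BrBr
Why: electrophilic addition of Br2 to the electron-rich exocyclic enol-ester alkene (not to the bromo-substituted ring alkene), then dehydrobromination across C5–C6, a sequence well known for 5-methylidene-2(5H)-furanones.

**Step 11**
Reactants: 20 4-bromo-5-(bromomethylidene)-3-[(1R)-1-(tert-butyldimethylsilyloxy)butyl]furan-2(5H)-one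
Product: 22 4-bromo-5-(dibromomethylidene)-3-[(1R)-1-(tert-butyldimethylsilyloxy)butyl]furan-2(5H)-one, via tribromide 21 (not isolated)
Conditions: Br2 (1.2 equiv), CH2Cl2, rt; then Et3N, 0 °C to rt
Reagents that add atoms: bromine, BrBr
Why: a second bromine addition and dehydrobromination at the same exocyclic alkene, in which both geometric isomers of 20 should converge on the one dibromomethylidene compound.

**Step 12**
Reactants: 22 4-bromo-5-(dibromomethylidene)-3-[(1R)-1-(tert-butyldimethylsilyloxy)butyl]furan-2(5H)-one
Product: 23 4-bromo-5-(dibromomethylidene)-3-[(1R)-1-hydroxybutyl]furan-2(5H)-one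
Conditions: HF (48% aq), MeCN, 0 °C to rt
Reagents that add atoms: none
Why: acidic fluoride desilylation avoids base and strong nucleophiles, to which the tribromo dienoate is sensitive, and should not ionise C1′ because a cation next to the electron-poor ring is disfavoured.

**Compound list**
1 | butanoyl chloride | CCCC(=O)Cl | starting material
2 | bis(trimethylsilyl)acetylene | C[Si](C)(C)C#C[Si](C)(C)C | starting material
3 | 1-(trimethylsilyl)hex-1-yn-3-one | CCCC(=O)C#C[Si](C)(C)C | intermediate
4 | (3R)-1-(trimethylsilyl)hex-1-yn-3-ol | CCC[C@@H](O)C#C[Si](C)(C)C | intermediate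
5 | (3R)-3-(tert-butyldimethylsilyloxy)-1-(trimethylsilyl)hex-1-yne | CCC[C@@H](O[Si](C)(C)C(C)(C)C)C#C[Si](C)(C)C | intermediate
6 | (3R)-3-(tert-butyldimethylsilyloxy)hex-1-yne | CCC[C@@H](O[Si](C)(C)C(C)(C)C)C#C | intermediate
7 | dichlorodiisopropylsilane | CC(C)[Si](Cl)(Cl)C(C)C | starting material
8 | allyl alcohol | C=CCO | starting material
9 | lithium acetylide of 6 | CCC[C@@H](O[Si](C)(C)C(C)(C)C)C#C[Li] | intermediate
10 | chloro[(3R)-3-(tert-butyldimethylsilyloxy)hex-1-yn-1-yl]diisopropylsilane | CCC[C@@H](O[Si](C)(C)C(C)(C)C)C#C[Si](Cl)(C(C)C)C(C)C | intermediate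
11 | (allyloxy)[(3R)-3-(tert-butyldimethylsilyloxy)hex-1-yn-1-yl]diisopropylsilane | CCC[C@@H](O[Si](C)(C)C(C)(C)C)C#C[Si](C(C)C)(C(C)C)OCC=C | intermediate
12 | ozonide (1,2,4-trioxolane) of 11, mixture at the trioxolane carbon | CCC[C@@H](O[Si](C)(C)C(C)(C)C)C#C[Si](C(C)C)(C(C)C)OCC1OCOO1 | intermediate
13 | 2-({[(3R)-3-(tert-butyldimethylsilyloxy)hex-1-yn-1-yl]diisopropylsilyl}oxy)acetaldehyde | CCC[C@@H](O[Si](C)(C)C(C)(C)C)C#C[Si](C(C)C)(C(C)C)OCC=O | intermediate
14 | silicon-bridged bicyclic butenolide (C3 side chain 1R, C4–Si(iPr)2–O–C6H2–C5, C5 epimers) | CCC[C@@H](O[Si](C)(C)C(C)(C)C)C1=C2C(CO[Si]2(C(C)C)C(C)C)OC1=O | intermediate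
15 | bromo(diisopropyl)silyl ether of 16 (C5 epimers) | CCC[C@@H](O[Si](C)(C)C(C)(C)C)C1=C(Br)C(CO[Si](Br)(C(C)C)C(C)C)OC1=O | intermediate
16 | 4-bromo-3-[(1R)-1-(tert-butyldimethylsilyloxy)butyl]-5-(hydroxymethyl)furan-2(5H)-one (C5 epimers) | CCC[C@@H](O[Si](C)(C)C(C)(C)C)C1=C(Br)C(CO)OC1=O | intermediate
17 | methanesulfonate of 16 (C5 epimers) | CCC[C@@H](O[Si](C)(C)C(C)(C)C)C1=C(Br)C(COS(C)(=O)=O)OC1=O | intermediate
18 | 4-bromo-3-[(1R)-1-(tert-butyldimethylsilyloxy)butyl]-5-methylidenefuran-2(5H)-one | CCC[C@@H](O[Si](C)(C)C(C)(C)C)C1=C(Br)C(=C)OC1=O | intermediate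
19 | 4,5-dibromo-5-(bromomethyl)-3-[(1R)-1-(tert-butyldimethylsilyloxy)butyl]furan-2(5H)-one (C5 epimers) | CCC[C@@H](O[Si](C)(C)C(C)(C)C)C1=C(Br)C(Br)(CBr)OC1=O | intermediate
20 | 4-bromo-5-(bromomethylidene)-3-[(1R)-1-(tert-butyldimethylsilyloxy)butyl]furan-2(5H)-one (Z/E mixture, geometry left open) | CCC[C@@H](O[Si](C)(C)C(C)(C)C)C1=C(Br)C(=CBr)OC1=O | intermediate
21 | 4,5-dibromo-5-(dibromomethyl)-3-[(1R)-1-(tert-butyldimethylsilyloxy)butyl]furan-2(5H)-one (C5 epimers) | CCC[C@@H](O[Si](C)(C)C(C)(C)C)C1=C(Br)C(Br)(C(Br)Br)OC1=O | intermediate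
22 | 4-bromo-5-(dibromomethylidene)-3-[(1R)-1-(tert-butyldimethylsilyloxy)butyl]furan-2(5H)-one | CCC[C@@H](O[Si](C)(C)C(C)(C)C)C1=C(Br)C(=C(Br)Br)OC1=O | intermediate
23 | 4-bromo-5-(dibromomethylidene)-3-[(1R)-1-hydroxybutyl]furan-2(5H)-one | CCC[C@@H](O)C1=C(Br)C(=C(Br)Br)OC1=O | target

**Step count**
Total: 12 steps. Longest linear sequence: 12 steps (1 and 2 to 23).

**Steps most likely to fail**

Step 7. The alkyne–aldehyde coupling may stall because both alkyne ends carry bulky groups, or the aldehyde may be lost by decarbonylation before cyclisation. The fallback uses known chemistry, sets out from 6 and returns at 16, and places bromine directly without a silicon tether. The lithium acetylide of 6 is added to (tert-butyldimethylsilyloxy)acetaldehyde to give the propargylic alcohol F1. Methyl chloroformate and pyridine convert it into the methyl carbonate F2. Carbonylation with Pd(OAc)2/PPh3 under CO in MeOH (SN2′ oxidative addition, CO insertion, methanolysis) gives the 2,3-dienoate F3. CuBr2 in aqueous acetone at 65 °C effects bromolactonisation, bromine going to the central allene carbon (C4) and the ester oxygen to C5, to give the bromobutenolide F4. HF·pyridine in pyridine/THF then removes the primary silyl ether selectively and delivers 16.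

Step 8. Ipso attack of bromine at C4 may not take place, because the alkene is hindered and electronically deactivated toward substitution at that carbon. The fallback uses known chemistry, sets out from 14 and returns at 18. Tamao–Fleming oxidation of the alkenyl(alkoxy)silane with KHF2 and mCPBA in DMF gives the 5-(hydroxymethyl)tetronic acid F5. This is used at once, because its free enol could expel the C1′ silyloxy group. Oxalyl bromide and DMF in CH2Cl2 (Vilsmeier-type bromide) turn the enol into the vinyl bromide and the primary alcohol into the alkyl bromide, giving the dibromide F6. Et3N added to the same flask eliminates HBr across C5–C6 to give 18.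

Step 6. Ozone may over-oxidise the silyl alkyne, or the alkynylsilyl ether may hydrolyse during the reductive work-up, so that the ynal is not obtained clean. The fallback sets out from the chlorosilane 10 (made as in step 5) and returns at 13. Compound 10 is capped with a large excess of ethylene glycol and imidazole to give the 2-hydroxyethyl silyl ether F7, which is oxidised with Dess–Martin periodinane (NaHCO3, CH2Cl2) to 13; no ozone is used.

**Further compounds**
F1 | step 7 | (5R)-1,5-bis(tert-butyldimethylsilyloxy)oct-3-yn-2-ol (C2 epimers) | CCC[C@@H](O[Si](C)(C)C(C)(C)C)C#CC(O)CO[Si](C)(C)C(C)(C)C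
F2 | step 7 | methyl carbonate of F1 | CCC[C@@H](O[Si](C)(C)C(C)(C)C)C#CC(OC(=O)OC)CO[Si](C)(C)C(C)(C)C
F3 | step 7 | methyl 2-[(1R)-1-(tert-butyldimethylsilyloxy)butyl]-5-(tert-butyldimethylsilyloxy)penta-2,3-dienoate (allene axis uncontrolled) | CCC[C@@H](O[Si](C)(C)C(C)(C)C)C(C(=O)OC)=C=CCO[Si](C)(C)C(C)(C)C
F4 | step 7 | 4-bromo-3-[(1R)-1-(tert-butyldimethylsilyloxy)butyl]-5-[(tert-butyldimethylsilyloxy)methyl]furan-2(5H)-one (C5 epimers) | CCC[C@@H](O[Si](C)(C)C(C)(C)C)C1=C(Br)C(CO[Si](C)(C)C(C)(C)C)OC1=O
F5 | step 8 | 4-hydroxy-5-(hydroxymethyl)-3-[(1R)-1-(tert-butyldimethylsilyloxy)butyl]furan-2(5H)-one (C5 epimers) | CCC[C@@H](O[Si](C)(C)C(C)(C)C)C1=C(O)C(CO)OC1=O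
F6 | step 8 | 4-bromo-5-(bromomethyl)-3-[(1R)-1-(tert-butyldimethylsilyloxy)butyl]furan-2(5H)-one (C5 epimers) | CCC[C@@H](O[Si](C)(C)C(C)(C)C)C1=C(Br)C(CBr)OC1=O
F7 | step 6 | 2-({[(3R)-3-(tert-butyldimethylsilyloxy)hex-1-yn-1-yl]diisopropylsilyl}oxy)ethanol | CCC[C@@H](O[Si](C)(C)C(C)(C)C)C#C[Si](C(C)C)(C(C)C)OCCO
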